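The route makes ring A of the flavone last. Ring A (C4a, C5, C6, C7, C8, C8a) is a phloroglucinol ring fused to the 4-pyranone ring C, so its C5–C6 bond is formed by an intramolecular Claisen condensation. The methyl carbon of an acetyl group attacks a methyl ester on the pyranone, and the resulting cyclic triketone aromatises to the 5,7-diol. The precursor is a 2-phenyl-3-methoxy-4-pyranone bearing that ester and, on the neighbouring ring carbon next to the ring oxygen, an sp3 carbon. This carbon carries both the acetyl group and the benzyl bridge to the O-benzyl-protected dihydrochalcone ring, and it becomes C8, which fixes the bridge position.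

Key step: step 11

Design remark: in precursor 18 both phenols of the dihydrochalcone ring are benzyl ethers. A free phenol ortho to the bridge could, under the base of step 11, add to the acetyl carbonyl (2-hydroxychroman, then 4H-chromene), add to the pyranone carbon next to the ring oxygen and open ring C, or expel the stabilised carbanion by retro-Michael fragmentation. For the same reason the bridge is made by alkylation with a benzylic bromide and not by addition to an ortho-quinone methide.

Assumption: 1, 2, 4, 7, 9 and 10 are taken as commercial; 3 is used as an E/Z mixture and 5, 13, 18 and 19 are racemic, which is without consequence because the target has no stereocentre.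

Step 1
Reactants: 1 methyl 4-methoxy-3-oxobutanoate; 2 1,1-dimethoxy-N,N-dimethylethan-1-amine
Product: 3 methyl 2-[1-(dimethylamino)ethylidene]-4-methoxy-3-oxobutanoate
Conditions: 2 (1.2 equiv), toluene, 50 °C
Reagents that add atoms: none
Why: Amide-acetal condensation (enaminone formation): the C2 methylene between ketone and ester is the only doubly activated position and condenses with 2 with loss of two methanol to give the push-pull alkene, whose geometry is labile and irrelevant.

Step 2
Reactants: 3 methyl 2-[1-(dimethylamino)ethylidene]-4-methoxy-3-oxobutanoate; 4 benzoyl chloride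
Product: 6 methyl 5-methoxy-2-methyl-4-oxo-6-phenyl-4H-pyran-3-carboxylate, via benzoylated enaminone 5 (not isolated)
Conditions: 3 + 4 added to LiN(SiMe3)2 (2.5 equiv), THF, −78 → 0 °C; then HCl (4 M in dioxane), rt
Reagents that add atoms: none
Why: Enaminone acylation–cyclocondensation to a 4-pyranone: the hindered amide base should deprotonate kinetically at the methoxy-bearing CH2 next to the ketone, C-benzoylation gives diketone 5, and under acid the benzoyl enol oxygen adds to the enamine carbon and expels dimethylamine (addition–elimination) to close the pyranone.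

Step 3
Reactants: 6 methyl 5-methoxy-2-methyl-4-oxo-6-phenyl-4H-pyran-3-carboxylate; 7 N-methoxy-N-methylacetamide
Product: 8 methyl 5-methoxy-4-oxo-2-(2-oxopropyl)-6-phenyl-4H-pyran-3-carboxylate
Conditions: LiN(SiMe3)2 (1.3 equiv), THF, −78 °C; 7, −78 → −20 °C; aq. NH4Cl
Reagents that add atoms: none
Why: Lateral metalation–acylation of a 2-methyl-4-pyranone: the methyl group is vinylogously activated by the ring ketone and the adjacent ester, its dienolate adds to the Weinreb amide, and the chelated tetrahedral adduct persists until the quench so that neither over-addition nor early ring closure onto the ester can occur.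

Step 4
Reactants: 9 2,4,6-trihydroxytoluene; 10 3-phenylpropanoyl chloride
Product: 11 1-(2,4,6-trihydroxy-3-methylphenyl)-3-phenylpropan-1-one
Conditions: AlCl3 (3.5 equiv), PhNO2, rt → 60 °C; then ice/HCl
Reagents that add atoms: none
Why: Friedel–Crafts acylation: the two free ring positions of 9 are equivalent by symmetry so only one regioisomer can form, and the acyl group deactivates the ring against a second acylation.

Step 5
Reactants: 11 1-(2,4,6-trihydroxy-3-methylphenyl)-3-phenylpropan-1-one
Product: 12 1-(2,6-dihydroxy-4-methoxy-3-methylphenyl)-3-phenylpropan-1-one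
Conditions: Me2SO4 (1.0 equiv), K2CO3 (1.0 equiv), acetone, rt → 40 °C
Reagents that add atoms: dimethyl sulfate, COS(=O)(=O)OC
Why: Selective Williamson O-methylation: the 4-OH para to the ketone is the most acidic hydroxyl and the only one that cannot hydrogen-bond to the carbonyl, so one equivalent of carbonate and of the hard methylating agent should etherify it first and at oxygen, not carbon.

Step 6
Reactants: 12 1-(2,6-dihydroxy-4-methoxy-3-methylphenyl)-3-phenylpropan-1-one
Product: 14 2,4-dihydroxy-6-methoxy-5-methyl-3-(3-phenylpropanoyl)benzaldehyde, via chloro ether 13 (not isolated)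
Conditions: Cl2CHOMe (1.5 equiv), TiCl4 (3 equiv), CH2Cl2, 0 °C → rt; then 1 M HCl
Reagents that add atoms: dichloromethyl methyl ether, ClC(Cl)OC; water, O
Why: Rieche formylation: the single remaining ring CH is activated by ortho-OH, ortho-OMe and para-OH and attacks the TiCl4-activated dichloromethyl ether to give chloro ether 13, which aqueous acid hydrolyses to the aldehyde, while the chromone-forming side reaction of formamide-based reagents with ortho-hydroxyaryl ketones is avoided.

Step 7
Reactants: 14 2,4-dihydroxy-6-methoxy-5-methyl-3-(3-phenylpropanoyl)benzaldehyde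
Product: 15 2,4-bis(benzyloxy)-6-methoxy-5-methyl-3-(3-phenylpropanoyl)benzaldehyde
Conditions: BnBr (2.6 equiv), K2CO3 (3 equiv), DMF, 60 °C
Reagents that add atoms: benzyl bromide, BrCc1ccccc1
Why: Williamson etherification: with every ring carbon now substituted only O-alkylation is possible, and warm DMF breaks the hydrogen bonds of the two chelated phenols so that both should be benzylated.

Step 8
Reactants: 15 2,4-bis(benzyloxy)-6-methoxy-5-methyl-3-(3-phenylpropanoyl)benzaldehyde
Product: 16 1-[2,6-bis(benzyloxy)-3-(hydroxymethyl)-4-methoxy-5-methylphenyl]-3-phenylpropan-1-one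
Conditions: NaBH4 (0.5 equiv), THF/MeOH, −20 → 0 °C
Reagents that add atoms: none
Why: Chemoselective hydride reduction: the aldehyde is far more electrophilic than the aryl ketone, which is twisted out of conjugation and shielded by two ortho benzyloxy groups, so a limited amount of NaBH4 at low temperature should reduce only the formyl group.

Step 9
Reactants: 16 1-[2,6-bis(benzyloxy)-3-(hydroxymethyl)-4-methoxy-5-methylphenyl]-3-phenylpropan-1-one
Product: 17 1-[2,6-bis(benzyloxy)-3-(bromomethyl)-4-methoxy-5-methylphenyl]-3-phenylpropan-1-one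
Conditions: CBr4 (1.3 equiv), PPh3 (1.3 equiv), CH2Cl2, 0 °C; short silica plug, used at once
Reagents that add atoms: carbon tetrabromide, BrC(Br)(Br)Br
Why: Appel reaction: the primary benzylic alcohol is converted to the bromide by SN2 displacement of its oxyphosphonium under neutral conditions that leave the benzyl ethers and the ketone untouched.

Step 10
Reactants: 8 methyl 5-methoxy-4-oxo-2-(2-oxopropyl)-6-phenyl-4H-pyran-3-carboxylate; 17 1-[2,6-bis(benzyloxy)-3-(bromomethyl)-4-methoxy-5-methylphenyl]-3-phenylpropan-1-one
Product: 18 methyl 2-{1-[2,4-bis(benzyloxy)-6-methoxy-5-methyl-3-(3-phenylpropanoyl)phenyl]-3-oxobutan-2-yl}-5-methoxy-4-oxo-6-phenyl-4H-pyran-3-carboxylate (racemic)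
Conditions: Cs2CO3 (1.2 equiv), DMF, 0 °C → rt
Reagents that add atoms: none
Why: C-alkylation of a stabilised enolate (SN2): the methylene of 8 is acidified by the ketone and by the pyranone/ester system, its soft enolate attacks the benzylic bromide at carbon, the hindered tertiary product resists a second alkylation, carbonate is too weak to enolise the methyl terminus so ring closure cannot start here, and the new stereocentre forms as a racemate that step 11 erases.

Step 11
Reactants: 18 methyl 2-{1-[2,4-bis(benzyloxy)-6-methoxy-5-methyl-3-(3-phenylpropanoyl)phenyl]-3-oxobutan-2-yl}-5-methoxy-4-oxo-6-phenyl-4H-pyran-3-carboxylate (racemic)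
Product: 20 8-{[2,4-bis(benzyloxy)-6-methoxy-5-methyl-3-(3-phenylpropanoyl)phenyl]methyl}-5,7-dihydroxy-3-methoxy-2-phenyl-4H-chromen-4-one, via cyclic triketone 19 (not isolated)
Conditions: LiN(i-Pr)2 (4 equiv), THF, −78 → 0 °C; then 1 M HCl
Reagents that add atoms: none
Why: Excess amide base removes first the doubly activated methine proton and then a proton of the acetyl methyl group, so the β-dicarbonyl-type dianion carries its reactive carbanion at the methyl terminus, which attacks the neighbouring ester carbonyl on the pyranone and expels methoxide. The closest known reaction type is the Claisen (Dieckmann-type) cyclisation of pyranone-masked polyketo esters to 5,7-dihydroxychromones. Ring A closes in a 6-exo-trig mode, and triketone 19 enolises twice to the aromatic 5,7-dihydroxy ring, which makes the sequence irreversible. No stereocentre is created and the one in 18 is erased. The step needs C-acylation through the methyl carbon and not through the methine carbon or the enolate oxygen: the methine carbon could only close a four-membered ring, and an enol lactone from O-acylation can be reopened by the liberated methoxide whereas aromatisation is not reversed. The bridge can only end up at C8 because it already sits on the carbon bonded to the future C8a, and the benzyl ethers exclude phenoxide-driven side reactions.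

Step 12
Reactants: 20 8-{[2,4-bis(benzyloxy)-6-methoxy-5-methyl-3-(3-phenylpropanoyl)phenyl]methyl}-5,7-dihydroxy-3-methoxy-2-phenyl-4H-chromen-4-one
Product: 21 8-{[2,4-dihydroxy-6-methoxy-5-methyl-3-(3-phenylpropanoyl)phenyl]methyl}-5,7-dihydroxy-3-methoxy-2-phenyl-4H-chromen-4-one (CNP0280022.0)
Conditions: H2 (1 atm), 10% Pd/C, EtOAc/MeOH, rt
Reagents that add atoms: none
Why: Catalytic hydrogenolysis of aryl benzyl ethers: both O–CH2Ph bonds are cleaved to toluene under neutral conditions, while the flavone enone, the hydrogen-bonded aryl ketone, the methyl ethers and the diarylmethane bridge should be inert at 1 atm and room temperature.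

Compound list
1 | methyl 4-methoxy-3-oxobutanoate | COCC(=O)CC(=O)OC | starting material
2 | 1,1-dimethoxy-N,N-dimethylethan-1-amine (N,N-dimethylacetamide dimethyl acetal) | CC(OC)(OC)N(C)C | starting material
3 | methyl 2-[1-(dimethylamino)ethylidene]-4-methoxy-3-oxobutanoate (E/Z mixture) | COCC(=O)C(C(=O)OC)=C(C)N(C)C | intermediate
4 | benzoyl chloride | O=C(Cl)c1ccccc1 | starting material
5 | methyl 2-[1-(dimethylamino)ethylidene]-4-methoxy-3,5-dioxo-5-phenylpentanoate (racemic, E/Z mixture) | COC(C(=O)c1ccccc1)C(=O)C(C(=O)OC)=C(C)N(C)C | intermediate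
6 | methyl 5-methoxy-2-methyl-4-oxo-6-phenyl-4H-pyran-3-carboxylate | COC(=O)c1c(C)oc(-c2ccccc2)c(OC)c1=O | intermediate
7 | N-methoxy-N-methylacetamide | CC(=O)N(C)OC | starting material
8 | methyl 5-methoxy-4-oxo-2-(2-oxopropyl)-6-phenyl-4H-pyran-3-carboxylate | COC(=O)c1c(CC(C)=O)oc(-c2ccccc2)c(OC)c1=O | intermediate
9 | 2,4,6-trihydroxytoluene | Cc1c(O)cc(O)cc1O | starting material
10 | 3-phenylpropanoyl chloride | O=C(Cl)CCc1ccccc1 | starting material
11 | 1-(2,4,6-trihydroxy-3-methylphenyl)-3-phenylpropan-1-one | Cc1c(O)cc(O)c(C(=O)CCc2ccccc2)c1O | intermediate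
12 | 1-(2,6-dihydroxy-4-methoxy-3-methylphenyl)-3-phenylpropan-1-one | COc1cc(O)c(C(=O)CCc2ccccc2)c(O)c1C | intermediate
13 | 1-{3-[chloro(methoxy)methyl]-2,6-dihydroxy-4-methoxy-5-methylphenyl}-3-phenylpropan-1-one (racemic) | COc1c(C)c(O)c(C(=O)CCc2ccccc2)c(O)c1C(Cl)OC | intermediate
14 | 2,4-dihydroxy-6-methoxy-5-methyl-3-(3-phenylpropanoyl)benzaldehyde | COc1c(C)c(O)c(C(=O)CCc2ccccc2)c(O)c1C=O | intermediate
15 | 2,4-bis(benzyloxy)-6-methoxy-5-methyl-3-(3-phenylpropanoyl)benzaldehyde | COc1c(C)c(OCc2ccccc2)c(C(=O)CCc2ccccc2)c(OCc2ccccc2)c1C=O | intermediate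
16 | 1-[2,6-bis(benzyloxy)-3-(hydroxymethyl)-4-methoxy-5-methylphenyl]-3-phenylpropan-1-one | COc1c(C)c(OCc2ccccc2)c(C(=O)CCc2ccccc2)c(OCc2ccccc2)c1CO | intermediate
17 | 1-[2,6-bis(benzyloxy)-3-(bromomethyl)-4-methoxy-5-methylphenyl]-3-phenylpropan-1-one | COc1c(C)c(OCc2ccccc2)c(C(=O)CCc2ccccc2)c(OCc2ccccc2)c1CBr | intermediate
18 | methyl 2-{1-[2,4-bis(benzyloxy)-6-methoxy-5-methyl-3-(3-phenylpropanoyl)phenyl]-3-oxobutan-2-yl}-5-methoxy-4-oxo-6-phenyl-4H-pyran-3-carboxylate (racemic) | COC(=O)c1c(C(Cc2c(OC)c(C)c(OCc3ccccc3)c(C(=O)CCc3ccccc3)c2OCc2ccccc2)C(C)=O)oc(-c2ccccc2)c(OC)c1=O | intermediate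
19 | 8-{[2,4-bis(benzyloxy)-6-methoxy-5-methyl-3-(3-phenylpropanoyl)phenyl]methyl}-3-methoxy-2-phenyl-6,8-dihydro-4H-chromene-4,5,7-trione (racemic) | COc1c(C)c(OCc2ccccc2)c(C(=O)CCc2ccccc2)c(OCc2ccccc2)c1CC1C(=O)CC(=O)c2c1oc(-c1ccccc1)c(OC)c2=O | intermediate
20 | 8-{[2,4-bis(benzyloxy)-6-methoxy-5-methyl-3-(3-phenylpropanoyl)phenyl]methyl}-5,7-dihydroxy-3-methoxy-2-phenyl-4H-chromen-4-one | COc1c(C)c(OCc2ccccc2)c(C(=O)CCc2ccccc2)c(OCc2ccccc2)c1Cc1c(O)cc(O)c2c(=O)c(OC)c(-c3ccccc3)oc12 | intermediate
21 | 8-{[2,4-dihydroxy-6-methoxy-5-methyl-3-(3-phenylpropanoyl)phenyl]methyl}-5,7-dihydroxy-3-methoxy-2-phenyl-4H-chromen-4-one | COc1c(C)c(O)c(C(=O)CCc2ccccc2)c(O)c1Cc1c(O)cc(O)c2c(=O)c(OC)c(-c3ccccc3)oc12 | target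

Total step count: 12. Longest linear sequence: 9 steps (steps 4 to 12, from 9).

Steps most likely to fail

Step 11. Proton shuffling may leave the polyanion as unreactive methine and aryl-ketone enolates, the pyranone ring may be opened by nucleophilic attack, or O-acylation may divert material to an enol lactone. The fallback builds ring A before the bridge; it sets out from 12 and returns to the route at 21. Phloroglucinol is acylated with methoxyacetonitrile (Hoesch reaction: ZnCl2, HCl, Et2O, then hot water) to 1-(2,4,6-trihydroxyphenyl)-2-methoxyethan-1-one F1. Allan–Robinson condensation of F1 (benzoic anhydride, sodium benzoate, 180 °C; then KOH, aq. EtOH) should give 5,7-dihydroxy-3-methoxy-2-phenyl-4H-chromen-4-one F2. Separately, 12 is aminomethylated at its only free ring position (Me2NH, aq. CH2O, EtOH) to the Mannich base 1-{3-[(dimethylamino)methyl]-2,6-dihydroxy-4-methoxy-5-methylphenyl}-3-phenylpropan-1-one F3. Heating F3 with F2 in dioxane should release the ortho-quinone methide, which alkylates ring A of F2; the C8-substituted product is 21 and has to be separated from the C6 isomer, since site selectivity is not secured in this variant.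

Step 2. Deprotonation may occur at the enamine methyl group instead of the methoxy-bearing CH2, the enolate may be benzoylated at oxygen, or the enol may close onto the ester to a 2-pyranone. The fallback reverses the order of the two bond formations; it sets out from 1 and returns at 6. The dianion of 1 (NaH, then n-BuLi, THF, 0 °C) is benzoylated at its only γ-carbon with methyl benzoate to give methyl 4-methoxy-3,5-dioxo-5-phenylpentanoate F4. Warming F4 with 2 in toluene should condense the acetal at the C2 methylene, and the benzoyl enol oxygen then displaces dimethylamine to close 6.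

Step 10. The electron-rich benzylic bromide may ionise and be lost to solvolysis or self-alkylation before it meets the enolate, or the ambident enolate may be alkylated at oxygen. The fallback avoids the halide; it sets out from 15 and 8 and returns at 18. Knoevenagel condensation of 15 with 8 (TiCl4, pyridine, THF, 0 °C → rt) should give the alkylidene ketone methyl 2-{1-[2,4-bis(benzyloxy)-6-methoxy-5-methyl-3-(3-phenylpropanoyl)phenyl]-3-oxobut-1-en-2-yl}-5-methoxy-4-oxo-6-phenyl-4H-pyran-3-carboxylate F5. Conjugate reduction of F5 with Hantzsch ester (diethyl 2,6-dimethyl-1,4-dihydropyridine-3,5-dicarboxylate, toluene, 60 °C) then delivers 18.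

Further compounds
F1 | step 11 | 1-(2,4,6-trihydroxyphenyl)-2-methoxyethan-1-one | COCC(=O)c1c(O)cc(O)cc1O
F2 | step 11 | 5,7-dihydroxy-3-methoxy-2-phenyl-4H-chromen-4-one | COc1c(-c2ccccc2)oc2cc(O)cc(O)c2c1=O
F3 | step 11 | 1-{3-[(dimethylamino)methyl]-2,6-dihydroxy-4-methoxy-5-methylphenyl}-3-phenylpropan-1-one | COc1c(C)c(O)c(C(=O)CCc2ccccc2)c(O)c1CN(C)C
F4 | step 2 | methyl 4-methoxy-3,5-dioxo-5-phenylpentanoate (racemic) | COC(C(=O)c1ccccc1)C(=O)CC(=O)OC
F5 | step 10 | methyl 2-{1-[2,4-bis(benzyloxy)-6-methoxy-5-methyl-3-(3-phenylpropanoyl)phenyl]-3-oxobut-1-en-2-yl}-5-methoxy-4-oxo-6-phenyl-4H-pyran-3-carboxylate (E/Z mixture) | COC(=O)c1c(C(=Cc2c(OC)c(C)c(OCc3ccccc3)c(C(=O)CCc3ccccc3)c2OCc2ccccc2)C(C)=O)oc(-c2ccccc2)c(OC)c1=O
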